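Everything rests on reading the four-carbon string C3–C2–C2'–C3' of the bipyrrole as a former buta-1,3-diyne. In ring A (N1, C2–C5) and ring B (N1', C2'–C5') each C2=C3 bond bears nitrogen at C2 and bromine at C3, trans to one another, as left by anti N/Br addition to a triple bond. One operation with a Br+ donor therefore closes both rings (N1–C2, N1'–C2') and places the two crowded bromines at C3 and C3'. Its substrate is octa-3,5-diyne bearing a tosylamide nitrogen on C1 and on C8. Sulfinate loss then aromatises both rings, and electrophilic bromination fills C4, C5, C4' and C5'.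

Key step: step 3

Remark: bipyrrole locants (N1, C2–C5, primed for ring B) are used for all cyclic compounds, and no compound has a stereocentre. The ring CH2 next to nitrogen in the bis-dihydropyrrole has no acidifying neighbour, so aromatisation is planned with an alkoxide base instead of an amidine base. The amine is taken as its free base (the hydrochloride would need one more equivalent of K2CO3).

Step 1
Reactants: 1 but-3-yn-1-amine; 2 p-toluenesulfonyl chloride
Product: 3 N-(but-3-yn-1-yl)-4-methylbenzenesulfonamide
Conditions: K2CO3, THF/H2O, 0 °C → rt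
Reagents that add atoms: p-toluenesulfonyl chloride (2), Cc1ccc(cc1)S(=O)(=O)Cl
Why: Schotten–Baumann-type N-sulfonylation, in which the primary amine outcompetes water and carbonate for the sulfonyl chloride, one equivalent of 2 limits bis-sulfonylation, and the terminal alkyne is inert.

Step 2
Reactants: 3 N-(but-3-yn-1-yl)-4-methylbenzenesulfonamide (two molecules)
Product: 4 N,N'-(octa-3,5-diyne-1,8-diyl)bis(4-methylbenzenesulfonamide)
Conditions: CuCl (10 mol %), TMEDA (20 mol %), air, acetone, rt
Reagents that add atoms: none
Why: Glaser–Hay oxidative homocoupling, in which the TMEDA-ligated copper acetylide is oxidised by O2 and two alkynyl units join to make the central C(sp)–C(sp) bond (the future C2–C2' bond), the sulfonamide N–H being a spectator at room temperature.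

Step 3
Reactants: 4 N,N'-(octa-3,5-diyne-1,8-diyl)bis(4-methylbenzenesulfonamide); 5 N-bromosuccinimide (2.1 equiv)
Product: 7 3,3'-dibromo-1,1'-ditosyl-4,4',5,5'-tetrahydro-1H,1'H-2,2'-bipyrrole, via monocyclised bromo-enyne sulfonamide 6 (not isolated)
Conditions: NBS (recrystallised), MeCN, 0 °C → rt, dark
Reagents that add atoms: N-bromosuccinimide (5), O=C1CCC(=O)N1Br
Why: NBS hands Br+ to one triple bond of 4 (bridged bromirenium or π-complex), the pendant sulfonamide nitrogen opens it from the opposite face at the inner carbon while its proton ends on succinimide, and the resulting enyne 6 goes through the same events at its remaining triple bond. The closest known reaction types are the 5-endo-dig halocyclisation (electrophilic aminohalogenation) of homopropargylic sulfonamides to 3-halo-4,5-dihydropyrroles and the double halocyclisation of 1,4-disubstituted buta-1,3-diynes to 3,3'-dihalo-2,2'-biheteroaryls, the changes here being bromine for iodine and an alkynyl substituent on the reacting alkyne. Ring A (bond N1–C2) and ring B (bond N1'–C2') are each closed in the 5-endo-dig mode. No stereocentre arises, and the trans placement of N and Br across each C2=C3 bond follows from anti addition and is locked by the ring. The step needs nitrogen at the inner and bromine at the outer alkyne carbon, which the CH2CH2 tether secures because closure onto the outer carbon would have to build a strained alkylidene-azetidine (4-exo-dig). It also needs the second Br+ to choose the alkyne of 6 over the new enamide, which is favoured because the sulfonyl group and the C3 bromine lower the enamide's nucleophilicity and C3 has no hydrogen to lose, so any attack there is reversible.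

Step 4
Reactants: 7 3,3'-dibromo-1,1'-ditosyl-4,4',5,5'-tetrahydro-1H,1'H-2,2'-bipyrrole
Product: 9 3,3'-dibromo-1H,1'H-2,2'-bipyrrole, via half-aromatised mono-tosyl bipyrrole 8 (not isolated)
Conditions: t-BuOK (5 equiv), DMSO–THF, Ar, 0 °C → rt; aq NH4Cl; crude product used at once
Reagents that add atoms: none
Why: Base-induced 1,2-elimination of p-toluenesulfinate across N1–C5 and N1'–C5', followed by a prototropic shift to the aromatic 1H-pyrrole, is the known desulfinative aromatisation of N-sulfonyl dihydropyrroles; a strong alkoxide in a dipolar medium makes up for the unactivated C5–H2, and the C3–Br bonds are safe because dehydrobromination would demand an allene inside a five-membered ring.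

Step 5
Reactants: 9 3,3'-dibromo-1H,1'H-2,2'-bipyrrole; 5 N-bromosuccinimide (4.2 equiv)
Product: 11 3,3',4,4',5,5'-hexabromo-1H,1'H-2,2'-bipyrrole, via 3,3',5,5'-tetrabromo-2,2'-bipyrrole 10 (not isolated)
Conditions: NBS, dry THF, −78 °C → rt, dark
Reagents that add atoms: N-bromosuccinimide (5), O=C1CCC(=O)N1Br
Why: Electrophilic aromatic substitution of an NH-pyrrole by NBS, in which the α-positions C5/C5' react first to give 10 and the β-positions C4/C4' follow, exhaustive bromination of pyrroles and 2,2'-bipyrroles being well established and ending when no ring C–H is left.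

Compound list
1 | but-3-yn-1-amine | C#CCCN | starting material
2 | p-toluenesulfonyl chloride | Cc1ccc(cc1)S(=O)(=O)Cl | starting material
3 | N-(but-3-yn-1-yl)-4-methylbenzenesulfonamide | C#CCCNS(=O)(=O)c1ccc(C)cc1 | intermediate
4 | N,N'-(octa-3,5-diyne-1,8-diyl)bis(4-methylbenzenesulfonamide) | Cc1ccc(cc1)S(=O)(=O)NCCC#CC#CCCNS(=O)(=O)c1ccc(C)cc1 | intermediate
5 | N-bromosuccinimide | O=C1CCC(=O)N1Br | starting material
6 | N-[4-(3-bromo-1-tosyl-4,5-dihydro-1H-pyrrol-2-yl)but-3-yn-1-yl]-4-methylbenzenesulfonamide | Cc1ccc(cc1)S(=O)(=O)NCCC#CC1=C(Br)CCN1S(=O)(=O)c1ccc(C)cc1 | intermediate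
7 | 3,3'-dibromo-1,1'-ditosyl-4,4',5,5'-tetrahydro-1H,1'H-2,2'-bipyrrole | Cc1ccc(cc1)S(=O)(=O)N1CCC(Br)=C1C1=C(Br)CCN1S(=O)(=O)c1ccc(C)cc1 | intermediate
8 | 3,3'-dibromo-1-tosyl-4,5-dihydro-1H,1'H-2,2'-bipyrrole | Cc1ccc(cc1)S(=O)(=O)N1CCC(Br)=C1c1[nH]ccc1Br | intermediate
9 | 3,3'-dibromo-1H,1'H-2,2'-bipyrrole | Brc1cc[nH]c1-c1[nH]ccc1Br | intermediate
10 | 3,3',5,5'-tetrabromo-1H,1'H-2,2'-bipyrrole | Brc1cc(Br)c([nH]1)-c1[nH]c(Br)cc1Br | intermediate
11 | 3,3',4,4',5,5'-hexabromo-1H,1'H-2,2'-bipyrrole | Brc1[nH]c(-c2[nH]c(Br)c(Br)c2Br)c(Br)c1Br | target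

Total step count: 5. Longest linear sequence: 5.

Steps most likely to fail

Step 3. Transfer of Br+ to the electron-poor conjugated diyne may be slower than N-bromination of the sulfonamide or simple dibromination of a triple bond, and the reaction may stall after the first ring closure. The fallback sets out from 4 and separates C–N from C–Br bond formation. Ph3PAuNTf2 (5 mol %) in toluene should bring about a double 5-endo-dig cycloisomerisation (intramolecular hydroamination of homopropargylic sulfonamides) to 1,1'-ditosyl-4,4',5,5'-tetrahydro-1H,1'H-2,2'-bipyrrole F1. Its enamide β-carbons C3 and C3' are then brominated with two equivalents of 5 in CH2Cl2 at −78 → 0 °C by Br+ addition and loss of the C3 proton. The route is rejoined at 7.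

Step 4. Removal of the unactivated C5 proton may be too slow, so that base-induced decomposition or loss of bromine from the liberated NH-pyrrole competes. The fallback sets out from 7 and replaces the internal redox elimination with an external oxidant. DDQ in refluxing toluene should dehydrogenate both rings to 3,3'-dibromo-1,1'-ditosyl-1H,1'H-2,2'-bipyrrole F2. Aqueous NaOH in dioxane then hydrolyses the two N-sulfonyl groups, the standard cleavage of N-tosylpyrroles. The route is rejoined at 9.

Step 5. Oxidative breakdown or oligomerisation of the α-unsubstituted NH-bipyrrole may outrun substitution. The fallback sets out from 9 and moderates the rings before bromination.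
- Boc2O and DMAP in MeCN should give di-tert-butyl 3,3'-dibromo-2,2'-bipyrrole-1,1'-dicarboxylate F3.
- Two equivalents of 5 in THF at −78 °C brominate C5 and C5', the known α-bromination of N-Boc pyrroles, to give di-tert-butyl 3,3',5,5'-tetrabromo-2,2'-bipyrrole-1,1'-dicarboxylate F4.
- K2CO3 in MeOH removes both carbamates.

The route is rejoined at 10, now isolated with its α-positions blocked. It takes up the last two bromines from 5 as in step 5 to reach 11.

Further compounds
F1 | step 3 | 1,1'-ditosyl-4,4',5,5'-tetrahydro-1H,1'H-2,2'-bipyrrole | Cc1ccc(cc1)S(=O)(=O)N1CCC=C1C1=CCCN1S(=O)(=O)c1ccc(C)cc1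
F2 | step 4 | 3,3'-dibromo-1,1'-ditosyl-1H,1'H-2,2'-bipyrrole | Cc1ccc(cc1)S(=O)(=O)n1ccc(Br)c1-c1c(Br)ccn1S(=O)(=O)c1ccc(C)cc1
F3 | step 5 | di-tert-butyl 3,3'-dibromo-2,2'-bipyrrole-1,1'-dicarboxylate | CC(C)(C)OC(=O)n1ccc(Br)c1-c1c(Br)ccn1C(=O)OC(C)(C)C
F4 | step 5 | di-tert-butyl 3,3',5,5'-tetrabromo-2,2'-bipyrrole-1,1'-dicarboxylate | CC(C)(C)OC(=O)n1c(Br)cc(Br)c1-c1c(Br)cc(Br)n1C(=O)OC(C)(C)C
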